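The route rests on disconnecting the C2–C3 bond of the pyranone ring C. A diazomethyl ketone on ring A, whose ortho oxygen (O1) already carries the ring B benzyl group, is decomposed by a chiral divalent-rhodium carboxylate. The carbenoid carbon (future C3) inserts into one of the two enantiotopic C–H bonds of the O1–CH2–aryl methylene (future C2). The step exploits the fact that C2 is at once α to O1 and benzylic to the electron-rich ring B, in a 1,6-relationship to the carbenoid carbon. In one operation it closes ring C, forms C2–C3 and sets the (2S) centre. The precursor arises from two protected halves by Mitsunobu etherification and diazo transfer.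

Key step: step 11

Remark: the sense of induction with Rh2(PTTL)4 (PTTL = N-phthaloyl-tert-leucinate) is not assigned in advance; the catalyst enantiomer found to give the (2S) centre is used.

**Ring A half (steps 1–4)**

Step 1
Reactants: 1 2,4-dihydroxyacetophenone; 2 3-chloro-3-methylbut-1-yne
Product: 3 1-[2-hydroxy-4-(2-methylbut-3-yn-2-yloxy)phenyl]ethan-1-one
Conditions: K2CO3, KI (cat.), acetone, reflux
Reagents that add atoms: none
Why: Williamson-type O-alkylation should occur only at the more acidic, non-chelated 4-OH, the 2-OH being locked in a hydrogen bond to the acetyl group.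

Step 2
Reactants: 3 1-[2-hydroxy-4-(2-methylbut-3-yn-2-yloxy)phenyl]ethan-1-one
Product: 4 1-[2-hydroxy-4-(2-methylbut-3-en-2-yloxy)phenyl]ethan-1-one
Conditions: H2 (1 atm), Pd/CaCO3 poisoned with Pb(OAc)2 (Lindlar catalyst), quinoline, EtOAc, rt
Reagents that add atoms: none
Why: Lindlar semihydrogenation should stop at the terminal alkene and leave the aryl ketone untouched.

Step 3
Reactants: 4 1-[2-hydroxy-4-(2-methylbut-3-en-2-yloxy)phenyl]ethan-1-one
Product: 6 1-[2,4-dihydroxy-3-(3-methylbut-2-en-1-yl)phenyl]ethan-1-one, via Claisen dienone 5 (not isolated)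
Conditions: N,N-diethylaniline, 130 °C
Reagents that add atoms: none
Why: The aromatic Claisen rearrangement ([3,3]-sigmatropic) of the 1,1-dimethylallyl ether should deliver the linear prenyl group to C3, the ortho position favoured by the bond fixation of the chelated 2-hydroxy ketone, after which dienone 5 tautomerises to the phenol.

Step 4
Reactants: 6 1-[2,4-dihydroxy-3-(3-methylbut-2-en-1-yl)phenyl]ethan-1-one
Product: 7 1-[2-hydroxy-3-(3-methylbut-2-en-1-yl)-4-(triisopropylsilyloxy)phenyl]ethan-1-one
Conditions: iPr3SiCl, imidazole, DMF, rt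
Reagents that add atoms: chlorotriisopropylsilane CC(C)[Si](Cl)(C(C)C)C(C)C
Why: Silylation should take place only at the free 4-OH because the 2-OH is chelated to the ketone and flanked by two ortho substituents.

**Ring B half (steps 5–8)**

Step 5
Reactants: 8 7-methoxy-2,2-dimethyl-2H-chromene (commercial, sold as precocene 1)
Product: 9 2,2-dimethyl-2H-chromen-7-ol
Conditions: NaSEt, DMF, 140 °C; aq. HCl work-up
Reagents that add atoms: none
Why: SN2 demethylation of the aryl methyl ether by ethanethiolate should proceed cleanly, since the 2,2-dimethylchromene offers no acidic or electrophilic site to the thiolate.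

Step 6
Reactants: 9 2,2-dimethyl-2H-chromen-7-ol
Product: 10 7-hydroxy-2,2-dimethyl-2H-chromene-6-carbaldehyde
Conditions: MgCl2, Et3N, (CH2O)n, MeCN, reflux
Reagents that add atoms: paraformaldehyde (as formaldehyde) C=O
Why: Magnesium phenoxide-directed ortho-formylation (Casnati–Skattebøl reaction, ortho-hydroxymethylation then hydride transfer to a second formaldehyde) should go to C6, because the other ortho position C8 is wedged between two oxygen substituents.

Step 7
Reactants: 10 7-hydroxy-2,2-dimethyl-2H-chromene-6-carbaldehyde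
Product: 11 2,2-dimethyl-7-(triisopropylsilyloxy)-2H-chromene-6-carbaldehyde
Conditions: iPr3SiCl, imidazole, DMF, rt to 40 °C
Reagents that add atoms: chlorotriisopropylsilane CC(C)[Si](Cl)(C(C)C)C(C)C
Why: Standard silylation of the only hydroxyl group, which should proceed in DMF although that hydroxyl is hydrogen-bonded to the aldehyde.

Step 8
Reactants: 11 2,2-dimethyl-7-(triisopropylsilyloxy)-2H-chromene-6-carbaldehyde
Product: 12 [2,2-dimethyl-7-(triisopropylsilyloxy)-2H-chromen-6-yl]methanol
Conditions: NaBH4, MeOH–THF, 0 °C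
Reagents that add atoms: none
Why: Borohydride reduction of the aldehyde at 0 °C should be clean, the hindered triisopropylsilyl group resisting migration from the phenolic oxygen to the new benzylic alkoxide.

**Union, key step and deprotection (steps 9–12)**

Step 9
Reactants: 7 1-[2-hydroxy-3-(3-methylbut-2-en-1-yl)-4-(triisopropylsilyloxy)phenyl]ethan-1-one; 12 [2,2-dimethyl-7-(triisopropylsilyloxy)-2H-chromen-6-yl]methanol
Product: 13 1-[2-{[2,2-dimethyl-7-(triisopropylsilyloxy)-2H-chromen-6-yl]methoxy}-3-(3-methylbut-2-en-1-yl)-4-(triisopropylsilyloxy)phenyl]ethan-1-one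
Conditions: PPh3, DIAD, THF, 0 °C to rt
Reagents that add atoms: none
Why: In this Mitsunobu etherification the chelated 2-OH of 7 is acidic enough to protonate the betaine, and its phenoxide should displace the primary benzylic oxyphosphonium ion under neutral conditions that spare both aryl silyl ethers.

Step 10
Reactants: 13 aryl benzyl ether methyl ketone (product of step 9)
Product: 15 2-diazo-1-[2-{[2,2-dimethyl-7-(triisopropylsilyloxy)-2H-chromen-6-yl]methoxy}-3-(3-methylbut-2-en-1-yl)-4-(triisopropylsilyloxy)phenyl]ethan-1-one, via trifluoroacetyl diketone 14 (not isolated)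
Conditions: LiN(SiMe3)2, THF, −78 °C, then CF3CO2CH2CF3; aq. HCl work-up; then MsN3, Et3N, H2O, MeCN, rt
Reagents that add atoms: methanesulfonyl azide CS(=O)(=O)N=[N+]=[N-] (the two diazo nitrogens); 2,2,2-trifluoroethyl trifluoroacetate O=C(OCC(F)(F)F)C(F)(F)F (the trifluoroacetyl group of 14, lost again)
Why: Deacylative Regitz diazo transfer should work because the kinetic lithium enolate of the methyl ketone is trifluoroacetylated to the activated diketone 14, which takes up N2 from the sulfonyl azide and loses the trifluoroacetyl group as the sulfonamide.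

Step 11
Reactants: 15 diazomethyl ketone (product of step 10)
Product: 16 (2S)-2-[2,2-dimethyl-7-(triisopropylsilyloxy)-2H-chromen-6-yl]-8-(3-methylbut-2-en-1-yl)-7-(triisopropylsilyloxy)-2,3-dihydro-4H-chromen-4-one
Conditions: the appropriate enantiomer of Rh2(PTTL)4 (2 mol%), CH2Cl2, 0 °C, slow addition of 15 at high dilution
Reagents that add atoms: none
Why: Rh2(PTTL)4 extrudes N2 from 15 to give an electrophilic rhodium carbenoid at the future C3, which inserts through a concerted, hydride-transfer-like three-centre transition state into a C–H bond of the O1–CH2–aryl methylene and so forms the C2–C3 bond. The closest known reaction type is the intramolecular C–H insertion of 2-alkoxyaryl diazomethyl ketones into the ether α-C–H bond under chiral divalent-rhodium carboxylate catalysis, which gives 2-substituted chroman-4-ones. Ring C closes in the 1,6-insertion mode (carbenoid carbon, C4, C4a, C8a, O1, C2), the six-membered ring being favoured because the only five-membered alternative is attack on O1 itself. The new C2 stereocentre is set by catalyst control, the chiral carboxylate pocket selecting one of the two enantiotopic benzylic hydrogens. The step needs C–H insertion to win over oxonium-ylide formation at O1 followed by 1,2-benzyl shift, over aromatic cycloaddition to ring B, and over cyclopropanation of the prenyl and chromene alkenes. O1 is a poor donor because it is conjugated to the ketone, the target C–H is doubly activated (α-oxygen and 2,4-dioxygenated benzylic), both alkenes are meta-disposed and reachable only through strained medium rings, and slow addition at high dilution suppresses bimolecular paths.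

Step 12
Reactants: 16 bis-silylated (2S)-flavanone (product of step 11)
Product: 17 (2S)-7-hydroxy-2-(7-hydroxy-2,2-dimethyl-2H-chromen-6-yl)-8-(3-methylbut-2-en-1-yl)-2,3-dihydro-4H-chromen-4-one (target)
Conditions: Bu4NF, AcOH (1:1), THF, 0 °C
Reagents that add atoms: none
Why: Fluoride should cleave both aryl silyl ethers, and the acetic acid buffer prevents a free phenoxide that could open ring C by retro-oxa-Michael reaction and erode the C2 stereocentre, while prenyl, chromene and ketone are inert.

**Compound list**

1 | 1-(2,4-dihydroxyphenyl)ethan-1-one (2,4-dihydroxyacetophenone) | CC(=O)c1ccc(O)cc1O | starting material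
2 | 3-chloro-3-methylbut-1-yne | CC(C)(Cl)C#C | starting material
3 | 1-[2-hydroxy-4-(2-methylbut-3-yn-2-yloxy)phenyl]ethan-1-one | CC(=O)c1ccc(OC(C)(C)C#C)cc1O | intermediate
4 | 1-[2-hydroxy-4-(2-methylbut-3-en-2-yloxy)phenyl]ethan-1-one | CC(=O)c1ccc(OC(C)(C)C=C)cc1O | intermediate
5 | 4-acetyl-3-hydroxy-2-(3-methylbut-2-en-1-yl)cyclohexa-3,5-dien-1-one (Claisen dienone, racemic at C2, formed in situ) | CC(=O)C1=C(O)C(CC=C(C)C)C(=O)C=C1 | intermediate
6 | 1-[2,4-dihydroxy-3-(3-methylbut-2-en-1-yl)phenyl]ethan-1-one | CC(=O)c1ccc(O)c(CC=C(C)C)c1O | intermediate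
7 | 1-[2-hydroxy-3-(3-methylbut-2-en-1-yl)-4-(triisopropylsilyloxy)phenyl]ethan-1-one | CC(=O)c1ccc(O[Si](C(C)C)(C(C)C)C(C)C)c(CC=C(C)C)c1O | intermediate
8 | 7-methoxy-2,2-dimethyl-2H-chromene | COc1ccc2c(c1)OC(C)(C)C=C2 | starting material
9 | 2,2-dimethyl-2H-chromen-7-ol | Oc1ccc2c(c1)OC(C)(C)C=C2 | intermediate
10 | 7-hydroxy-2,2-dimethyl-2H-chromene-6-carbaldehyde | O=Cc1cc2c(cc1O)OC(C)(C)C=C2 | intermediate
11 | 2,2-dimethyl-7-(triisopropylsilyloxy)-2H-chromene-6-carbaldehyde | O=Cc1cc2c(cc1O[Si](C(C)C)(C(C)C)C(C)C)OC(C)(C)C=C2 | intermediate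
12 | [2,2-dimethyl-7-(triisopropylsilyloxy)-2H-chromen-6-yl]methanol | OCc1cc2c(cc1O[Si](C(C)C)(C(C)C)C(C)C)OC(C)(C)C=C2 | intermediate
13 | 1-[2-{[2,2-dimethyl-7-(triisopropylsilyloxy)-2H-chromen-6-yl]methoxy}-3-(3-methylbut-2-en-1-yl)-4-(triisopropylsilyloxy)phenyl]ethan-1-one | CC(=O)c1ccc(O[Si](C(C)C)(C(C)C)C(C)C)c(CC=C(C)C)c1OCc1cc2c(cc1O[Si](C(C)C)(C(C)C)C(C)C)OC(C)(C)C=C2 | intermediate
14 | 1-[2-{[2,2-dimethyl-7-(triisopropylsilyloxy)-2H-chromen-6-yl]methoxy}-3-(3-methylbut-2-en-1-yl)-4-(triisopropylsilyloxy)phenyl]-4,4,4-trifluorobutane-1,3-dione (formed in situ) | O=C(CC(=O)C(F)(F)F)c1ccc(O[Si](C(C)C)(C(C)C)C(C)C)c(CC=C(C)C)c1OCc1cc2c(cc1O[Si](C(C)C)(C(C)C)C(C)C)OC(C)(C)C=C2 | intermediate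
15 | 2-diazo-1-[2-{[2,2-dimethyl-7-(triisopropylsilyloxy)-2H-chromen-6-yl]methoxy}-3-(3-methylbut-2-en-1-yl)-4-(triisopropylsilyloxy)phenyl]ethan-1-one | [N-]=[N+]=CC(=O)c1ccc(O[Si](C(C)C)(C(C)C)C(C)C)c(CC=C(C)C)c1OCc1cc2c(cc1O[Si](C(C)C)(C(C)C)C(C)C)OC(C)(C)C=C2 | intermediate
16 | (2S)-2-[2,2-dimethyl-7-(triisopropylsilyloxy)-2H-chromen-6-yl]-8-(3-methylbut-2-en-1-yl)-7-(triisopropylsilyloxy)-2,3-dihydro-4H-chromen-4-one | CC(C)=CCc1c(O[Si](C(C)C)(C(C)C)C(C)C)ccc2c1O[C@H](c1cc3c(cc1O[Si](C(C)C)(C(C)C)C(C)C)OC(C)(C)C=C3)CC2=O | intermediate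
17 | (2S)-7-hydroxy-2-(7-hydroxy-2,2-dimethyl-2H-chromen-6-yl)-8-(3-methylbut-2-en-1-yl)-2,3-dihydro-4H-chromen-4-one | CC(C)=CCc1c(O)ccc2c1O[C@H](c1cc3c(cc1O)OC(C)(C)C=C3)CC2=O | target

**Step count**

Total: 12 steps. Longest linear sequence: 8 steps (steps 1–4 then 9–12; the branch through steps 5–8 then 9–12 is equally long).

**Steps most likely to fail**

Step 11. The carbenoid may be diverted to oxonium-ylide formation at O1 followed by 1,2-migration of the electron-rich benzyl group, or discrimination between the two enantiotopic hydrogens may be poor. The fallback sets out from 13 and comes back to the route at 16, closing the same C2–C3 bond through a cation instead of a carbenoid. Ketone 13 is converted with KN(SiMe3)2 and Ac2O (THF, −78 °C) into the enol acetate F1. Treatment of F1 with DDQ, 2,6-dichloropyridine and LiClO4 over 4 Å molecular sieves in 1,2-dichloroethane at rt should abstract hydride from the doubly activated O1–CH2–aryl methylene. The resulting aryl-stabilised oxocarbenium ion is captured by the enol acetate (known DDQ-mediated oxidative C–H cleavage with cyclisation of a tethered enol acetate to a 2-aryl-pyran-4-one), giving the racemic flavanone F2. Preparative HPLC on a chiral stationary phase (amylose tris(3,5-dimethylphenylcarbamate), hexane/2-propanol) then separates 16 from the (2R)-enantiomer F3, which is discarded.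

Step 9. The hindered, hydrogen-bonded phenol may react slowly, leaving time for alkylation of the reduced azodicarboxylate or for ionisation and self-condensation of the electron-rich benzylic oxyphosphonium species. The fallback sets out from 12 and comes back at 13, replacing redox condensation by classical alkylation. Alcohol 12 is converted under Appel conditions (CBr4, PPh3, CH2Cl2, 0 °C) into the benzylic bromide F4. F4 is used at once to alkylate phenol 7 (K2CO3, dry acetone, 50 °C), a Williamson etherification that the triisopropylsilyl ethers should tolerate in the absence of water and fluoride.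

Step 6. Regiocontrol between C6 and C8 may be incomplete, and over-hydroxymethylation or oligomerisation through an ortho-quinone methide may consume the electron-rich phenol. The fallback sets out from 8 and comes back at 10, putting in the formyl group before the phenol is freed. Vilsmeier–Haack formylation of 8 (POCl3, DMF, 0 to 60 °C, aqueous hydrolysis) should attack C6, which is para to the ring oxygen and ortho to the methoxy group, while C8 is shielded by both oxygen substituents. This gives 7-methoxy-2,2-dimethyl-2H-chromene-6-carbaldehyde F5. Chelation-assisted cleavage of the methoxy group ortho to the aldehyde with BCl3 (CH2Cl2, −78 to 0 °C) then gives 10, and step 5 is no longer needed.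

**Further compounds**

F1 | step 11 | 1-[2-{[2,2-dimethyl-7-(triisopropylsilyloxy)-2H-chromen-6-yl]methoxy}-3-(3-methylbut-2-en-1-yl)-4-(triisopropylsilyloxy)phenyl]ethenyl acetate (enol acetate of 13) | C=C(OC(C)=O)c1ccc(O[Si](C(C)C)(C(C)C)C(C)C)c(CC=C(C)C)c1OCc1cc2c(cc1O[Si](C(C)C)(C(C)C)C(C)C)OC(C)(C)C=C2
F2 | step 11 | racemic 2-[2,2-dimethyl-7-(triisopropylsilyloxy)-2H-chromen-6-yl]-8-(3-methylbut-2-en-1-yl)-7-(triisopropylsilyloxy)-2,3-dihydro-4H-chromen-4-one | CC(C)=CCc1c(O[Si](C(C)C)(C(C)C)C(C)C)ccc2c1OC(c1cc3c(cc1O[Si](C(C)C)(C(C)C)C(C)C)OC(C)(C)C=C3)CC2=O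
F3 | step 11 | (2R)-2-[2,2-dimethyl-7-(triisopropylsilyloxy)-2H-chromen-6-yl]-8-(3-methylbut-2-en-1-yl)-7-(triisopropylsilyloxy)-2,3-dihydro-4H-chromen-4-one | CC(C)=CCc1c(O[Si](C(C)C)(C(C)C)C(C)C)ccc2c1O[C@@H](c1cc3c(cc1O[Si](C(C)C)(C(C)C)C(C)C)OC(C)(C)C=C3)CC2=O
F4 | step 9 | 6-(bromomethyl)-2,2-dimethyl-7-(triisopropylsilyloxy)-2H-chromene | BrCc1cc2c(cc1O[Si](C(C)C)(C(C)C)C(C)C)OC(C)(C)C=C2
F5 | step 6 | 7-methoxy-2,2-dimethyl-2H-chromene-6-carbaldehyde | O=Cc1cc2c(cc1OC)OC(C)(C)C=C2
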